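## Analysis of the target

- **Structure.** The target (C52H44O21) is the procyanidin trimer (−)-epicatechin-(4β→8)-(+)-catechin-(4α→8)-(+)-catechin. O3 of its bottom unit carries the ester of (S)-1-hydroxy-6-oxocyclohex-2-ene-1-carboxylic acid. It holds three 2-arylchroman units (each with a benzo ring, a pyran ring and a catechol ring) and one cyclohexenone ring.
- **Stereocentres.** There are nine. C2 and C3 of the three pyran rings (2R,3R on top; 2R,3S in the middle and at the bottom) are those of commercial flavonoids. Three must be made: C4 of the top pyran ring (aryl β, trans to O3), C4 of the middle pyran ring (aryl α, trans to O3), and the remote quaternary C1 (S) of the cyclohexenone ring.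
- **Feature that defines the skeleton.** This is the pair of sp3–sp2 bonds C4(top pyran ring)–C8(middle benzo ring) and C4(middle pyran ring)–C8(bottom benzo ring). Only the middle unit is engaged at both ends, as donor at C8 and as acceptor at C4. It can therefore serve as a linchpin whose two polarities are switched on one after the other, so that both bonds form in one operation from three monomers.
- **The acyl part.** It is a tertiary α-hydroxy-β-keto ester with a β,γ-alkene (C2=C3). Base cleaves it (retro-Claisen cleavage, ketol shifts). It is formally a hydrate of a salicylate and can aromatise. Its alkene would be saturated under the hydrogenolysis that benzyl ethers need. Its parent acid is a β-keto acid that loses CO2.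
- **The flavan part.** The interflavan bonds are scrambled by strong acid. The twelve phenols (three catechols) oxidise above neutral pH.
- **What makes it hard.** Every flavan is both a potential donor and a potential acceptor, so oligomerisation must be stopped at the trimer. C8 has to win over C6. Once the cyclohexenone ring is on board, no base, no H2, no oxidant and no strong acid may follow.

## Retrosynthetic reasoning

**18 to 17.** The last operation only frees four phenols of the top unit from silyl ethers, with buffered fluoride in an acidic medium. No bond of the skeleton is touched. The one deprotection that follows the entry of the cyclohexenone ring is one this ring tolerates.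

**17 to 15 + 12 + 9 (key disconnection).**
- Both C4–C8 bonds are cut at once, which takes the trimer back to three monomers.
- The cut is placed there because each of these bonds joins a cation-stabilising benzylic carbon to the most electron-rich aromatic CH of the next unit.
- The middle unit 12 can be given a C4 leaving group (sulfur) that is silent while its C8 acts as donor and is woken later by a soft silver salt.
- 15 carries an oxygen leaving group for a hard Lewis acid, and its own nucleophilic positions are blocked by silyl ethers.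
- 9 has no leaving group and already carries the finished ester, unprotected.
- The forward reaction has to form two C–C bonds and two stereocentres in one flask, with each monomer playing one role at a time.

**9 to 7 (through 8) and 7 to 5.**
- The cyclohexenone ring is not built. It is read as a reduced, ipso-hydroxylated salicylate.
- Its ketone is the enol ether carbon of a 1,4-dihydroanisate, and its C2=C3 alkene is the second alkene left by the arene reduction.
- Only the C1–O bond is missing. Cutting that bond leads to the ester 5.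
- The planar dienolate 6 of ester 5 is oxidised under the control of the neighbouring flavan stereocentres.
- What is gained is a masked, storable acyl donor instead of a β-keto acid.

**5 to 2 + 4, 4 to 3, 2 to 1.** The ester C–O bond is cut at the monomer stage, where only one secondary alcohol is present. 4 is the dearomatised form of commercial 3. 2 is 1 with its four phenols silylated.

**12 to 10 (through 11).** The C4–S bond is traced to the C4 carbonyl of unprotected 10. Reduction to the diol 11 and ionisation install the relay group without any protecting group, and C2 and C3 are bought.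

**15 to 14 to 13.** The C4–O bond of the top unit comes from oxidation of the benzylic C4–H of silylated 13. The same silyl groups later act as caps and fall in the last step.

## Alternatives that were turned down

**Alternative 1: the textbook route.**
- *Disconnection.* The ester C–O bond is cut last and the two C4–C8 bonds one at a time, all in the benzyl ether series.
- *Forward key step.* C4-alkoxylated tetra-O-benzyl monomers are joined twice by TMSOTf to give the dodeca-O-benzyl trimer A1. O3 of the bottom unit is then acylated with the free acid A2, and the benzyl ethers are removed with H2 over Pd(OH)2/C.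
- *Why turned down.* A2 is a β-keto acid and decarboxylates on activation. Three secondary alcohols of A1 would have to be told apart. Twelve hydrogenolyses cannot spare the C2=C3 alkene of the acyl ring. Each unit also needs its own protection, activation and isolation, so the count is far higher.

**Alternative 2: polarity reversal at C8.**
- *Disconnection.* The C4(middle)–C8(bottom) bond is made by carbonyl addition.
- *Forward key step.* A C8-lithiated, fully benzylated bottom unit adds to the C4 carbonyl of a fully benzylated dihydroflavonol to give the tertiary carbinol A3. Ionic reduction (Et3SiH, acid) then removes the hydroxyl group.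
- *Why turned down.* The method is regiospecific and cannot oligomerise. However, hydride enters the diaryl cation anti to O3, which places the bottom benzo ring cis to O3, the wrong C4 epimer, and the same holds for the top bond. The organolithium also forbids an early ester, so the late acylation and the hydrogenolysis problem of Alternative 1 come back.

**Alternative 3: skeletal ring expansion to the cyclohexenone ring.**
- *Disconnection.* The C1–C2 bond of that ring arises by migration.
- *Forward key step.* An α-ketol rearrangement of the 1-hydroxycyclopent-2-enyl glyoxylate A4 (chelating Lewis acid such as Cu(OTf)2 with a bisoxazoline) shifts the vinyl carbon to the ketone carbon. This creates C1 and the six-membered ring together.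
- *Why turned down.* Vinyl and alkyl migration compete. The shift is reversible, and the alkyl shift leads to a conjugated, more stable enone. The carbinol centre of A4 would have to be set first. A4 costs more steps than the arene reduction, and nothing is won for the interflavan bonds.

Key step: step 9

Assumption: 12 is written as its 3,4-trans (4α) epimer. Its C4 configuration is erased in step 9, so any epimer formed beside it need not be removed. TBS = tert-butyldimethylsilyl.

## Route

Step 1
Reactants: 1 (+)-catechin
Product: 2 5,7,3',4'-tetrakis-O-TBS-(+)-catechin (3-OH free)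
Conditions: TBSCl (4.4 equiv), imidazole, DMF, 0 °C to rt
Reagents that add atoms: tert-butyldimethylsilyl chloride, CC(C)(C)[Si](C)(C)Cl
Why: Silyl ether formation is much faster at the four phenols than at the hindered secondary 3-OH, so the reaction should stop at the tetrasilyl ether; no stereocentre is touched.

Step 2
Reactants: 3 2-methoxybenzoic acid
Product: 4 (±)-2-methoxycyclohexa-2,5-diene-1-carboxylic acid
Conditions: Li, NH3(l)–THF, −78 °C; NH4Cl; cold extraction at pH 4
Reagents that add atoms: none
Why: Birch reduction: the carboxylate directs the new hydrogens to C1 and C4 and the methoxy group stays on a double bond, so the masked ketone and the later C2=C3 alkene are placed in one step. C1 is racemic here and is erased in step 4.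

Step 3
Reactants: 2 5,7,3',4'-tetrakis-O-TBS-(+)-catechin; 4 (±)-2-methoxycyclohexa-2,5-diene-1-carboxylic acid
Product: 5 3-O-(2-methoxycyclohexa-2,5-diene-1-carbonyl)-5,7,3',4'-tetrakis-O-TBS-(+)-catechin (both epimers at the acyl C1)
Conditions: DCC, DMAP (cat.), CH2Cl2, 0 °C to rt
Reagents that add atoms: none
Why: Steglich esterification of the only free, equatorial alcohol, as known for 3-O-acylation of phenol-protected catechins. The enol ether keeps the acid from behaving as a β-keto acid, and both C1 epimers are carried on because they converge in step 4.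

Step 4
Reactants: 5 3-O-(2-methoxycyclohexa-2,5-diene-1-carbonyl)-5,7,3',4'-tetrakis-O-TBS-(+)-catechin
Product: 7 3-O-[(1S)-1-hydroxy-2-methoxycyclohexa-2,5-diene-1-carbonyl]-5,7,3',4'-tetrakis-O-TBS-(+)-catechin, via sodium dienolate 6 (not isolated)
Conditions: NaN(SiMe3)2, THF, −78 °C; 2-(phenylsulfonyl)-3-phenyloxaziridine, −78 °C; AcOH
Reagents that add atoms: 2-(phenylsulfonyl)-3-phenyloxaziridine, O=S(=O)(c1ccccc1)N1OC1c1ccccc1
Why: Davis oxidation of the cross-conjugated dienolate 6, which reacts at its central carbon as in Birch reductive alkylations. Sodium bridged between the enolate oxygen and the methoxy oxygen fixes the enolate geometry, and the silylated catechol ring at C2 (trans to the ester oxygen, as in a trans-2-phenylcyclohexyl auxiliary) covers the face turned to C2. Oxygen should therefore arrive from the face turned to C4, which corresponds to S at C1.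

Step 5
Reactants: 7 3-O-[(1S)-1-hydroxy-2-methoxycyclohexa-2,5-diene-1-carbonyl]-5,7,3',4'-tetrakis-O-TBS-(+)-catechin
Product: 9 (+)-catechin 3-O-[(1S)-1-hydroxy-6-oxocyclohex-2-ene-1-carboxylate], via tetrasilyl keto ester 8 (not isolated)
Conditions: 48% aq. HF, MeCN–THF, 0 °C to rt
Reagents that add atoms: water, O
Why: Acid hydrolysis of the enol ether gives ketone 8, whose alkene cannot move into conjugation because C1 is quaternary; HF then cleaves the four aryl silyl ethers. The medium stays acidic, which the α-hydroxy-β-keto ester tolerates, and C1 bears no hydrogen, so it cannot epimerise.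

Step 6
Reactants: 10 (+)-taxifolin
Product: 12 4α-benzylsulfanyl-(+)-catechin, via leucocyanidin 11 (not isolated)
Conditions: NaBH4, EtOH, 0 °C, Ar; then PhCH2SH (excess), AcOH, rt
Reagents that add atoms: phenylmethanethiol, SCc1ccccc1
Why: Borohydride reduces the C4 ketone of unprotected 10 to the 2,3-trans-3,4-trans diol 11. In acetic acid 11 ionises to the C4 cation, and the excess thiol, a far better nucleophile than any benzo ring, traps it mainly anti to O3 (SN1 thioether formation as in the thiolysis of flavan-3,4-diols).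

Step 7
Reactants: 13 (−)-epicatechin
Product: 14 5,7,3',4'-tetrakis-O-TBS-(−)-epicatechin (3-OH free)
Conditions: TBSCl (4.4 equiv), imidazole, DMF, 0 °C to rt
Reagents that add atoms: tert-butyldimethylsilyl chloride, CC(C)(C)[Si](C)(C)Cl
Why: Same phenol-selective silylation as in step 1; the axial 3-OH is even slower to react.

Step 8
Reactants: 14 5,7,3',4'-tetrakis-O-TBS-(−)-epicatechin
Product: 15 4β-(2-ethoxyethoxy)-5,7,3',4'-tetrakis-O-TBS-(−)-epicatechin
Conditions: DDQ, 2-ethoxyethanol, CH2Cl2, rt
Reagents that add atoms: 2-ethoxyethanol, CCOCCO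
Why: DDQ abstracts hydride from the benzylic C4–H, which is activated by three ring oxygens (oxidative C4 alkoxylation known for O-protected flavan-3-ols). The alcohol adds to the cation from the β face, anti to O3 and to the C2 aryl group. Aryl silyl ethers are inert to DDQ under such conditions.

Step 9
Reactants: 15 4β-(2-ethoxyethoxy)-5,7,3',4'-tetrakis-O-TBS-(−)-epicatechin; 12 4α-benzylsulfanyl-(+)-catechin; 9 (+)-catechin 3-O-[(1S)-1-hydroxy-6-oxocyclohex-2-ene-1-carboxylate]
Product: 17 5,7,3',4'-tetrakis-O-TBS-(−)-epicatechin-(4β→8)-(+)-catechin-(4α→8)-(+)-catechin 3-O-[(1S)-1-hydroxy-6-oxocyclohex-2-ene-1-carboxylate], via dimeric thioether 16 (not isolated)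
Conditions: (a) 15, 12 (1 equiv each), Yb(OTf)3 (cat.), 4 Å sieves, THF–CH2Cl2, −20 to 0 °C; (b) same flask: 9, 2,6-di-tert-butyl-4-methylpyridine, AgOTf, −20 to 0 °C, dark
Reagents that add atoms: none
Why: In stage a the hard, oxophilic Yb(OTf)3 ionises only the C4–O bond of 15 to the benzylic cation stabilised by the 5-, 7- and ring oxygens, and C8 of the free phloroglucinol-type benzo ring of 12 attacks it in a Friedel–Crafts alkylation to give 16. In stage b the soft monovalent silver salt removes the benzylsulfanyl group of 16, and the new cation at C4 of the middle pyran ring is captured by C8 of 9. The closest known reactions are the rare-earth triflate condensation of 4-(2-ethoxyethoxy)flavans with flavan-3-ols, the silver-salt activation of unprotected 4-benzylsulfanylflavan-3-ols, and the orthogonal use of oxygen and sulfur leaving groups in flavan oligomer synthesis; what is new is only that both run in one flask with unprotected donors. No ring is closed; two C–C bonds join three monomers into the complete skeleton. At C4 of the top unit the donor enters from the β face, anti to the axial O3 and the C2 aryl group, which gives the 3,4-trans (4β) bond. At C4 of the middle unit the half-chair 2,3-trans cation is attacked anti to O3, from the α face, which gives the 3,4-trans (4α) bond, and since the C–S configuration is lost both epimers of 12 converge. The step needs each monomer to play one role at a time: 15 is an acceptor only, because its C6 and C8 are flanked by bulky, less donating silyl ethers; 12 is a donor only in stage a, because its C–S bond ignores the hard acid; and 9 has no leaving group, so neither an excess of a partner nor capping halogens are needed. C8 over C6 follows the innate preference of 5,7-dihydroxyflavans, and the hindered pyridine takes up the triflic acid so that the first interflavan bond and the acyl ring never meet strong acid.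

Step 10
Reactants: 17 5,7,3',4'-tetrakis-O-TBS-(−)-epicatechin-(4β→8)-(+)-catechin-(4α→8)-(+)-catechin 3-O-[(1S)-1-hydroxy-6-oxocyclohex-2-ene-1-carboxylate]
Product: 18 (−)-epicatechin-(4β→8)-(+)-catechin-(4α→8)-(+)-catechin 3-O-[(1S)-1-hydroxy-6-oxocyclohex-2-ene-1-carboxylate] (target)
Conditions: HF·pyridine, pyridine–THF, 0 °C to rt; Sephadex LH-20
Reagents that add atoms: none
Why: Fluoride cleavage of four aryl silyl ethers in a weakly acidic buffer. This leaves the alkene, the α-hydroxy-β-keto ester and both interflavan bonds alone and touches no stereocentre.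

## Compound list

1 | (+)-catechin, (2R,3S)-2-(3,4-dihydroxyphenyl)chromane-3,5,7-triol | O[C@H]1Cc2c(O)cc(O)cc2O[C@@H]1c1ccc(O)c(O)c1 | starting material
2 | 5,7,3',4'-tetrakis-O-TBS-(+)-catechin | O[C@H]1Cc2c(O[Si](C)(C)C(C)(C)C)cc(O[Si](C)(C)C(C)(C)C)cc2O[C@@H]1c1ccc(O[Si](C)(C)C(C)(C)C)c(O[Si](C)(C)C(C)(C)C)c1 | intermediate
3 | 2-methoxybenzoic acid | COc1ccccc1C(=O)O | starting material
4 | (±)-2-methoxycyclohexa-2,5-diene-1-carboxylic acid | COC1=CCC=CC1C(=O)O | intermediate
5 | 3-O-(2-methoxycyclohexa-2,5-diene-1-carbonyl)-5,7,3',4'-tetrakis-O-TBS-(+)-catechin (epimers at acyl C1) | COC1=CCC=CC1C(=O)O[C@H]1Cc2c(O[Si](C)(C)C(C)(C)C)cc(O[Si](C)(C)C(C)(C)C)cc2O[C@@H]1c1ccc(O[Si](C)(C)C(C)(C)C)c(O[Si](C)(C)C(C)(C)C)c1 | intermediate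
6 | sodium dienolate of 5 (enolate O cis to the methoxy-bearing carbon) | COC1=CCC=C/C1=C(/[O-])O[C@H]1Cc2c(O[Si](C)(C)C(C)(C)C)cc(O[Si](C)(C)C(C)(C)C)cc2O[C@@H]1c1ccc(O[Si](C)(C)C(C)(C)C)c(O[Si](C)(C)C(C)(C)C)c1.[Na+] | intermediate
7 | 3-O-[(1S)-1-hydroxy-2-methoxycyclohexa-2,5-diene-1-carbonyl]-5,7,3',4'-tetrakis-O-TBS-(+)-catechin | COC1=CCC=C[C@@]1(O)C(=O)O[C@H]1Cc2c(O[Si](C)(C)C(C)(C)C)cc(O[Si](C)(C)C(C)(C)C)cc2O[C@@H]1c1ccc(O[Si](C)(C)C(C)(C)C)c(O[Si](C)(C)C(C)(C)C)c1 | intermediate
8 | 3-O-[(1S)-1-hydroxy-6-oxocyclohex-2-ene-1-carbonyl]-5,7,3',4'-tetrakis-O-TBS-(+)-catechin | O=C1CCC=C[C@@]1(O)C(=O)O[C@H]1Cc2c(O[Si](C)(C)C(C)(C)C)cc(O[Si](C)(C)C(C)(C)C)cc2O[C@@H]1c1ccc(O[Si](C)(C)C(C)(C)C)c(O[Si](C)(C)C(C)(C)C)c1 | intermediate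
9 | (+)-catechin 3-O-[(1S)-1-hydroxy-6-oxocyclohex-2-ene-1-carboxylate] | O=C1CCC=C[C@@]1(O)C(=O)O[C@H]1Cc2c(O)cc(O)cc2O[C@@H]1c1ccc(O)c(O)c1 | intermediate
10 | (+)-taxifolin, (2R,3R)-dihydroquercetin | O=C1c2c(O)cc(O)cc2O[C@H](c2ccc(O)c(O)c2)[C@H]1O | starting material
11 | (2R,3S,4R)-leucocyanidin (2,3-trans-3,4-trans flavan-3,4-diol) | O[C@@H]1c2c(O)cc(O)cc2O[C@H](c2ccc(O)c(O)c2)[C@H]1O | intermediate
12 | 4α-benzylsulfanyl-(+)-catechin | c1ccccc1CS[C@@H]1c2c(O)cc(O)cc2O[C@H](c2ccc(O)c(O)c2)[C@H]1O | intermediate
13 | (−)-epicatechin, (2R,3R)-2-(3,4-dihydroxyphenyl)chromane-3,5,7-triol | O[C@@H]1Cc2c(O)cc(O)cc2O[C@@H]1c1ccc(O)c(O)c1 | starting material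
14 | 5,7,3',4'-tetrakis-O-TBS-(−)-epicatechin | O[C@@H]1Cc2c(O[Si](C)(C)C(C)(C)C)cc(O[Si](C)(C)C(C)(C)C)cc2O[C@@H]1c1ccc(O[Si](C)(C)C(C)(C)C)c(O[Si](C)(C)C(C)(C)C)c1 | intermediate
15 | 4β-(2-ethoxyethoxy)-5,7,3',4'-tetrakis-O-TBS-(−)-epicatechin | CCOCCO[C@H]1c2c(O[Si](C)(C)C(C)(C)C)cc(O[Si](C)(C)C(C)(C)C)cc2O[C@H](c2ccc(O[Si](C)(C)C(C)(C)C)c(O[Si](C)(C)C(C)(C)C)c2)[C@@H]1O | intermediate
16 | 5,7,3',4'-tetrakis-O-TBS-(−)-epicatechin-(4β→8)-[4α-benzylsulfanyl-(+)-catechin] | c1ccccc1CS[C@@H]3c4c(O)cc(O)c([C@H]5c6c(O[Si](C)(C)C(C)(C)C)cc(O[Si](C)(C)C(C)(C)C)cc6O[C@H](c6ccc(O[Si](C)(C)C(C)(C)C)c(O[Si](C)(C)C(C)(C)C)c6)[C@@H]5O)c4O[C@H](c4ccc(O)c(O)c4)[C@H]3O | intermediate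
17 | 5,7,3',4'-tetrakis-O-TBS-(−)-epicatechin-(4β→8)-(+)-catechin-(4α→8)-(+)-catechin 3-O-[(1S)-1-hydroxy-6-oxocyclohex-2-ene-1-carboxylate] | O=C1CCC=C[C@@]1(O)C(=O)O[C@H]1Cc2c(O)cc(O)c([C@@H]3c4c(O)cc(O)c([C@H]5c6c(O[Si](C)(C)C(C)(C)C)cc(O[Si](C)(C)C(C)(C)C)cc6O[C@H](c6ccc(O[Si](C)(C)C(C)(C)C)c(O[Si](C)(C)C(C)(C)C)c6)[C@@H]5O)c4O[C@H](c4ccc(O)c(O)c4)[C@H]3O)c2O[C@@H]1c1ccc(O)c(O)c1 | intermediate
18 | (−)-epicatechin-(4β→8)-(+)-catechin-(4α→8)-(+)-catechin 3-O-[(1S)-1-hydroxy-6-oxocyclohex-2-ene-1-carboxylate] | O=C1CCC=C[C@@]1(O)C(=O)O[C@H]1Cc2c(O)cc(O)c([C@@H]3c4c(O)cc(O)c([C@H]5c6c(O)cc(O)cc6O[C@H](c6ccc(O)c(O)c6)[C@@H]5O)c4O[C@H](c4ccc(O)c(O)c4)[C@H]3O)c2O[C@@H]1c1ccc(O)c(O)c1 | target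

## Step count and risks

Total step count: 10.

Longest linear sequence: 6 (steps 1, 3, 4, 5, 9, 10).

### Least certain steps

**Step 9 (key step).**
- *What may go wrong.* The roles may not separate fully. Possible failures are attack at C6 instead of C8 on the unprotected benzo rings, only moderate facial selectivity at the 2,3-trans cation of the middle unit, slow leakage of the C–S bond in stage a, and acid-induced scrambling of the first interflavan bond in stage b.
- *Fallback.* The thioether relay is given up and the chain is built from the bottom in two separate operations. The fallback sets out from 10 and 9.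
  - 10 is reduced to 11 as in step 6, and the remaining hydride is destroyed with acetic acid.
  - 11 is run slowly into an excess of 9 in dilute aqueous-ethanolic HCl at rt, the classical condensation of a flavan-3,4-diol with a flavan-3-ol.
  - This should give the dimer (+)-catechin-(4α→8)-(+)-catechin 3-O-[(1S)-1-hydroxy-6-oxocyclohex-2-ene-1-carboxylate] F1, with recovery of unreacted 9.
  - F1 is purified and alkylated at C8 of its upper benzo ring by 15 with Yb(OTf)3 as in stage a. The route is rejoined at 17.

**Step 8.**
- *What may go wrong.* Hydride abstraction may be sluggish, because silyl ethers are weaker donors than the alkyl ethers of the precedents. Oxidative loss of the catechol silyl groups may compete.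
- *Fallback.* The C4–heteroatom bond is taken from a natural interflavan bond instead of from C–H oxidation. The fallback by-passes 13 and 14 and comes back at 15.
  - Commercial procyanidin B2 F2 is cleaved with phenylmethanethiol in acetic acid–ethanol (thiolysis). This gives 13, which is returned to step 7, and 4β-benzylsulfanyl-(−)-epicatechin F3.
  - Silylation as in step 7 gives 4β-benzylsulfanyl-5,7,3',4'-tetrakis-O-TBS-(−)-epicatechin F4.
  - AgOTf, 2,6-di-tert-butyl-4-methylpyridine and 2-ethoxyethanol exchange sulfur for oxygen from the β face to give 15.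

**Step 4.**
- *What may go wrong.* Facial selectivity may be poor (or of the wrong sense) at a centre three bonds away from the controlling stereocentres. Oxidation at a terminal dienolate carbon and addition of the dienolate to the sulfonimine are further risks.
- *Fallback.* C1 is set by enzymatic dearomatisation, whose absolute sense matches the target. The fallback sets out from 2 and comes back at 8.
  - Sodium benzoate F5 is dihydroxylated by whole cells of Cupriavidus necator B9 (benzoate 1,2-dioxygenase) to (1S,2R)-1,2-dihydroxycyclohexa-3,5-diene-1-carboxylic acid F6.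
  - Diimide (dipotassium azodicarboxylate, AcOH) saturates the less hindered alkene next to the secondary carbinol. This gives (1S,6R)-1,6-dihydroxycyclohex-2-ene-1-carboxylic acid F7.
  - 2,2-Dimethoxypropane with an acid catalyst gives the acetonide acid F8.
  - DCC/DMAP coupling with 2 gives the acetonide ester F9.
  - Aqueous acetic acid frees the diol ester F10.
  - Dess–Martin periodinane oxidises the only secondary alcohol to give 8.

**Step 5.**
- *What may go wrong.* The bis-allylic tertiary alcohol may lose water and aromatise to the anisate before the enol ether is hydrolysed.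
- *Fallback.* The order is reversed, so that this alcohol and the enol ether never coexist. The fallback sets out from 5 and comes back at 8.
  - Oxalic acid in wet THF hydrolyses 5 to the β-keto ester 3-O-(6-oxocyclohex-2-ene-1-carbonyl)-5,7,3',4'-tetrakis-O-TBS-(+)-catechin F11.
  - The enol of F11 is hydroxylated at C1 under neutral conditions (CeCl3·7H2O cat., O2, i-PrOH), under the same shielding by the catechol ring, to give 8.

## Further compounds

F1 | step 9 | (+)-catechin-(4α→8)-(+)-catechin 3-O-[(1S)-1-hydroxy-6-oxocyclohex-2-ene-1-carboxylate] (ester on the lower unit) | O=C1CCC=C[C@@]1(O)C(=O)O[C@H]1Cc2c(O)cc(O)c([C@@H]3c4c(O)cc(O)cc4O[C@H](c4ccc(O)c(O)c4)[C@H]3O)c2O[C@@H]1c1ccc(O)c(O)c1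
F2 | step 8 | procyanidin B2, (−)-epicatechin-(4β→8)-(−)-epicatechin | O[C@@H]1Cc2c(O)cc(O)c([C@H]3c4c(O)cc(O)cc4O[C@H](c4ccc(O)c(O)c4)[C@@H]3O)c2O[C@@H]1c1ccc(O)c(O)c1
F3 | step 8 | 4β-benzylsulfanyl-(−)-epicatechin | c1ccccc1CS[C@H]1c2c(O)cc(O)cc2O[C@H](c2ccc(O)c(O)c2)[C@@H]1O
F4 | step 8 | 4β-benzylsulfanyl-5,7,3',4'-tetrakis-O-TBS-(−)-epicatechin | c1ccccc1CS[C@H]1c2c(O[Si](C)(C)C(C)(C)C)cc(O[Si](C)(C)C(C)(C)C)cc2O[C@H](c2ccc(O[Si](C)(C)C(C)(C)C)c(O[Si](C)(C)C(C)(C)C)c2)[C@@H]1O
F5 | step 4 | sodium benzoate | [Na+].[O-]C(=O)c1ccccc1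
F6 | step 4 | (1S,2R)-1,2-dihydroxycyclohexa-3,5-diene-1-carboxylic acid | O[C@@H]1C=CC=C[C@@]1(O)C(=O)O
F7 | step 4 | (1S,6R)-1,6-dihydroxycyclohex-2-ene-1-carboxylic acid | O[C@@H]1CCC=C[C@@]1(O)C(=O)O
F8 | step 4 | 1,6-O-isopropylidene derivative of F7 (acetonide acid) | CC1(C)O[C@@H]2CCC=C[C@@]2(O1)C(=O)O
F9 | step 4 | ester of F8 with O3 of 2 | CC1(C)O[C@@H]2CCC=C[C@@]2(O1)C(=O)O[C@H]1Cc2c(O[Si](C)(C)C(C)(C)C)cc(O[Si](C)(C)C(C)(C)C)cc2O[C@@H]1c1ccc(O[Si](C)(C)C(C)(C)C)c(O[Si](C)(C)C(C)(C)C)c1
F10 | step 4 | 3-O-[(1S,6R)-1,6-dihydroxycyclohex-2-ene-1-carbonyl]-5,7,3',4'-tetrakis-O-TBS-(+)-catechin | O[C@@H]1CCC=C[C@@]1(O)C(=O)O[C@H]1Cc2c(O[Si](C)(C)C(C)(C)C)cc(O[Si](C)(C)C(C)(C)C)cc2O[C@@H]1c1ccc(O[Si](C)(C)C(C)(C)C)c(O[Si](C)(C)C(C)(C)C)c1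
F11 | step 5 | 3-O-(6-oxocyclohex-2-ene-1-carbonyl)-5,7,3',4'-tetrakis-O-TBS-(+)-catechin (enolisable at acyl C1) | O=C1CCC=CC1C(=O)O[C@H]1Cc2c(O[Si](C)(C)C(C)(C)C)cc(O[Si](C)(C)C(C)(C)C)cc2O[C@@H]1c1ccc(O[Si](C)(C)C(C)(C)C)c(O[Si](C)(C)C(C)(C)C)c1
A1 | alternative 1 | dodeca-O-benzyl-(−)-epicatechin-(4β→8)-(+)-catechin-(4α→8)-(+)-catechin (three free 3-OH) | O[C@H]1Cc2c(OCc7ccccc7)cc(OCc7ccccc7)c([C@@H]3c4c(OCc7ccccc7)cc(OCc7ccccc7)c([C@H]5c6c(OCc7ccccc7)cc(OCc7ccccc7)cc6O[C@H](c6ccc(OCc7ccccc7)c(OCc7ccccc7)c6)[C@@H]5O)c4O[C@H](c4ccc(OCc7ccccc7)c(OCc7ccccc7)c4)[C@H]3O)c2O[C@@H]1c1ccc(OCc7ccccc7)c(OCc7ccccc7)c1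
A2 | alternative 1 | (S)-1-hydroxy-6-oxocyclohex-2-ene-1-carboxylic acid | O=C1CCC=C[C@@]1(O)C(=O)O
A3 | alternative 2 | tertiary C4 carbinol from a perbenzylated catechin-8-yl lithium and perbenzylated taxifolin (C4 configuration open) | c7ccccc7CO[C@H]1Cc2c(OCc7ccccc7)cc(OCc7ccccc7)c(C3(O)c4c(OCc7ccccc7)cc(OCc7ccccc7)cc4O[C@H](c4ccc(OCc7ccccc7)c(OCc7ccccc7)c4)[C@H]3OCc7ccccc7)c2O[C@@H]1c1ccc(OCc7ccccc7)c(OCc7ccccc7)c1
A4 | alternative 3 | 3-O-[2-(1-hydroxycyclopent-2-en-1-yl)-2-oxoacetyl]-5,7,3',4'-tetrakis-O-TBS-(+)-catechin (carbinol configuration open) | OC1(C=CCC1)C(=O)C(=O)O[C@H]1Cc2c(O[Si](C)(C)C(C)(C)C)cc(O[Si](C)(C)C(C)(C)C)cc2O[C@@H]1c1ccc(O[Si](C)(C)C(C)(C)C)c(O[Si](C)(C)C(C)(C)C)c1
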